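**Plan**

- Retrosynthetic cuts: first the three O‑benzyl bonds and the C1–O bond (traced back to a C1–B bond), then, in one operation, the C1–ring A and C2–ring B bonds.
- Enabling feature: C1 (the carbinol carbon, carrying ring A, the 4‑hydroxy‑3‑methoxyphenyl ring) and C2 (carrying ring B, the 4‑hydroxy‑3,5‑dimethoxyphenyl ring, and the C3 hydroxymethyl) are directly bonded, each holds exactly one aryl group, and the C1 oxygen can be delivered as boron.
- Forward: no ring is built (rings A and B are bought). The C1–C2–C3 chain enters as a (Z)‑3‑benzyloxypropenyl boronic ester, which is joined with a ring A aryllithium and a ring B aryl triflate in one palladium‑catalysed conjunctive coupling; C–B oxidation and debenzylation follow.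
- Stereochemistry: the C1/C2 relative configuration comes from anti addition of the two aryl groups across the Z‑alkene, the absolute configuration from a chiral ferrocenyl diphosphine on palladium, and the C–B oxidation retains it.
- Boron carries the hindered cis‑1,2‑dimethylacenaphthene‑1,2‑diol ("mac" diol) in place of pinacol, because β‑substituted alkenyl pinacol boronates tend to divert into direct Suzuki–Miyaura coupling.

Key step: step 7

Assumption: the (Rp,Rp) antipode of the ferrocenyl diphosphine is taken to steer palladium to the alkene face that leads to the (1S,2S) series; both antipodes are commercial, so the other one is used if the sense of induction turns out opposite.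

**Route**

Step 1
Reactants: 1 acenaphthoquinone
Product: 2 cis‑1,2‑dimethyl‑1,2‑dihydroacenaphthylene‑1,2‑diol (mac diol; meso)
Conditions: AlMe3 (4 equiv), toluene, 0 °C to rt; aq HCl; recrystallisation
Reagents that add atoms: trimethylaluminium, C[Al](C)C
Why: Twofold 1,2‑addition of an organoaluminium reagent to a 1,2‑diketone; the second methyl should enter anti to the bulky aluminium alkoxide left by the first, so the meso cis‑diol (the only isomer able to span one boron atom) is expected to predominate and is purified by crystallisation.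

Step 2
Reactants: 3 benzyl propargyl ether; 4 catecholborane; 2 mac diol
Product: 6 (Z)‑3‑benzyloxyprop‑1‑enylboronic ester of mac diol 2, via catechol boronate 5 (not isolated)
Conditions: [Rh(cod)Cl]2 (1.5 mol %), P(i‑Pr)3 (6 mol %), Et3N, cyclohexane, rt (slight excess of 3); then 2, rt
Reagents that add atoms: none
Why: Rhodium‑catalysed trans‑hydroboration of a terminal alkyne, which runs through a rhodium vinylidene and adds H and B in a formal anti sense to give the Z‑alkenylboronate, followed by the routine exchange of the labile catechol ester for an aliphatic cis‑1,2‑diol; the mac ester is expected to be crystalline, so residual E isomer can be removed.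

Step 3
Reactants: 7 4‑bromo‑2‑methoxyphenol
Product: 8 1‑benzyloxy‑4‑bromo‑2‑methoxybenzene
Conditions: BnBr, K2CO3, DMF, rt
Reagents that add atoms: benzyl bromide, BrCc1ccccc1
Why: Williamson ether synthesis of a phenoxide with a benzylic bromide.

Step 4
Reactants: 9 syringaldehyde
Product: 10 4‑benzyloxy‑3,5‑dimethoxybenzaldehyde
Conditions: BnBr, K2CO3, DMF, 60 °C
Reagents that add atoms: benzyl bromide, BrCc1ccccc1
Why: Williamson ether synthesis; gentle heating compensates for the two flanking methoxy groups.

Step 5
Reactants: 10 4‑benzyloxy‑3,5‑dimethoxybenzaldehyde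
Product: 12 4‑benzyloxy‑3,5‑dimethoxyphenol, via aryl formate 11 (not isolated)
Conditions: mCPBA, CH2Cl2, rt; then KOH, MeOH/H2O, rt; acidic work‑up
Reagents that add atoms: meta‑chloroperbenzoic acid, O=C(OO)c1cccc(Cl)c1
Why: Baeyer–Villiger oxidation of an electron‑rich benzaldehyde (Dakin‑type route to a phenol), in which the para‑alkoxy aryl group migrates in preference to hydride and the formate is saponified in the same flask.

Step 6
Reactants: 12 4‑benzyloxy‑3,5‑dimethoxyphenol
Product: 13 4‑benzyloxy‑3,5‑dimethoxyphenyl trifluoromethanesulfonate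
Conditions: Tf2O, pyridine, CH2Cl2, 0 °C
Reagents that add atoms: triflic anhydride, O=S(=O)(OS(=O)(=O)C(F)(F)F)C(F)(F)F
Why: O‑sulfonylation of an unhindered phenol with triflic anhydride and an amine base.

Step 7
Reactants: 8 1‑benzyloxy‑4‑bromo‑2‑methoxybenzene; 6 (Z)‑3‑benzyloxyprop‑1‑enylboronic ester of mac diol; 13 4‑benzyloxy‑3,5‑dimethoxyphenyl trifluoromethanesulfonate
Product: 16 (1S,2S)‑3‑benzyloxy‑1‑(4‑benzyloxy‑3‑methoxyphenyl)‑2‑(4‑benzyloxy‑3,5‑dimethoxyphenyl)propylboronic ester of mac diol 2, via aryllithium 14 (not isolated), via lithium ate complex 15 (not isolated)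
Conditions: 8, t‑BuLi (2.0 equiv), Et2O, −78 °C; then 6, −78 °C to rt; solvent switch to THF; then 13, NaOTf, Pd(OAc)2 (2 mol %), (Rp,Rp)‑1,1'‑bis[bis(4‑methoxy‑3,5‑dimethylphenyl)phosphino]‑2,2'‑bis[(S)‑α‑(dimethylamino)benzyl]ferrocene (2.4 mol %), THF, 60 °C, inert atmosphere
Reagents that add atoms: none
Why: Oxidative addition of triflate 13 to zerovalent palladium (formed in situ from Pd(OAc)2 and kept cationic because NaOTf removes the bromide left by the lithium–bromine exchange) gives a divalent arylpalladium species that binds the C1=C2 π bond of ate complex 15; this activation triggers a 1,2‑metallate shift in which ring A moves from boron to C1 anti to palladium while the C2–Pd bond forms, and reductive elimination with retention then joins C2 to ring B. The closest known reaction type is the palladium/ferrocenyl‑diphosphine‑catalysed enantioselective conjunctive cross‑coupling of β‑substituted alkenylboron ate complexes bearing the mac diol with aryl triflates. No ring is closed in this step. The relative configuration of C1 and C2 follows from the stereospecific anti addition of the two aryl groups across the Z‑alkene (boron and C3 cis), which corresponds to the (1S,2S)/(1R,2R) pair, and the absolute configuration from the alkene face that the C2‑symmetric diphosphine lets palladium occupy. The step needs conjunctive coupling to win over direct Suzuki‑type transmetalation, which the bulky mac diol secures by shielding the boronate oxygens, and reductive elimination to win over β‑hydride or β‑alkoxide elimination toward C3, which the chelating diphosphine secures by leaving no vacant cis site on palladium.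

Step 8
Reactants: 16 boronic ester
Product: 17 (1S,2S)‑3‑benzyloxy‑1‑(4‑benzyloxy‑3‑methoxyphenyl)‑2‑(4‑benzyloxy‑3,5‑dimethoxyphenyl)propan‑1‑ol
Conditions: NaOH (aq), H2O2 (30 % aq), THF, 0 °C to rt
Reagents that add atoms: hydrogen peroxide, OO
Why: Hydroperoxide oxidation of a secondary alkylboronic ester, in which C1 migrates from boron to oxygen with retention, so the configuration set in step 7 is carried over unchanged while the benzyl‑protected phenols are inert.

Step 9
Reactants: 17 tribenzyl alcohol
Product: 18 (1S,2S)‑1‑(4‑hydroxy‑3‑methoxyphenyl)‑2‑(4‑hydroxy‑3,5‑dimethoxyphenyl)propane‑1,3‑diol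
Conditions: H2 (1 atm), Pd/C (10 wt %), EtOAc/EtOH, rt, acid‑free, stopped when the aliphatic benzyl ether is consumed
Reagents that add atoms: none
Why: Heterogeneous catalytic hydrogenolysis of two aryl benzyl ethers and one alkyl benzyl ether under neutral conditions, which should leave the secondary benzylic hydroxyl and both stereocentres untouched.

**Compound list**

1 | acenaphthoquinone (acenaphthylene‑1,2‑dione) | O=C1C(=O)c2cccc3cccc1c23 | starting material
2 | mac diol, cis‑(1R,2S)‑1,2‑dimethyl‑1,2‑dihydroacenaphthylene‑1,2‑diol (meso) | C[C@]1(O)c2cccc3cccc(c23)[C@@]1(C)O | intermediate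
3 | benzyl propargyl ether | C#CCOCc1ccccc1 | starting material
4 | catecholborane (1,3,2‑benzodioxaborole) | B1Oc2ccccc2O1 | starting material
5 | (Z)‑2‑(3‑benzyloxyprop‑1‑enyl)‑1,3,2‑benzodioxaborole | c1ccccc1COC/C=C\B1Oc2ccccc2O1 | intermediate (not isolated)
6 | (Z)‑3‑benzyloxyprop‑1‑enylboronic ester of mac diol (boron bridging both oxygens of 2) | c1ccccc1COC/C=C\B1O[C@@]2(C)c3cccc4cccc(c34)[C@@]2(C)O1 | intermediate
7 | 4‑bromo‑2‑methoxyphenol | COc1cc(Br)ccc1O | starting material
8 | 1‑benzyloxy‑4‑bromo‑2‑methoxybenzene | COc1cc(Br)ccc1OCc1ccccc1 | intermediate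
9 | syringaldehyde (4‑hydroxy‑3,5‑dimethoxybenzaldehyde) | COc1cc(C=O)cc(OC)c1O | starting material
10 | 4‑benzyloxy‑3,5‑dimethoxybenzaldehyde | COc1cc(C=O)cc(OC)c1OCc1ccccc1 | intermediate
11 | 4‑benzyloxy‑3,5‑dimethoxyphenyl formate | COc1cc(OC=O)cc(OC)c1OCc1ccccc1 | intermediate (not isolated)
12 | 4‑benzyloxy‑3,5‑dimethoxyphenol | COc1cc(O)cc(OC)c1OCc1ccccc1 | intermediate
13 | 4‑benzyloxy‑3,5‑dimethoxyphenyl trifluoromethanesulfonate | COc1cc(OS(=O)(=O)C(F)(F)F)cc(OC)c1OCc1ccccc1 | intermediate
14 | 4‑benzyloxy‑3‑methoxyphenyllithium | COc1cc([Li])ccc1OCc1ccccc1 | intermediate (not isolated)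
15 | lithium [(Z)‑3‑benzyloxyprop‑1‑enyl](4‑benzyloxy‑3‑methoxyphenyl)borate of mac diol (configuration at boron unspecified) | [Li+].COc1cc([B-]2(/C=C\COCc3ccccc3)O[C@@]3(C)c4cccc5cccc(c45)[C@@]3(C)O2)ccc1OCc1ccccc1 | intermediate (not isolated)
16 | (1S,2S)‑3‑benzyloxy‑1‑(4‑benzyloxy‑3‑methoxyphenyl)‑2‑(4‑benzyloxy‑3,5‑dimethoxyphenyl)propylboronic ester of mac diol | COc1cc([C@@H](B2O[C@@]3(C)c4cccc5cccc(c45)[C@@]3(C)O2)[C@H](COCc2ccccc2)c2cc(OC)c(OCc3ccccc3)c(OC)c2)ccc1OCc1ccccc1 | intermediate
17 | (1S,2S)‑3‑benzyloxy‑1‑(4‑benzyloxy‑3‑methoxyphenyl)‑2‑(4‑benzyloxy‑3,5‑dimethoxyphenyl)propan‑1‑ol | COc1cc([C@@H](O)[C@H](COCc2ccccc2)c2cc(OC)c(OCc3ccccc3)c(OC)c2)ccc1OCc1ccccc1 | intermediate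
18 | (1S,2S)‑1‑(4‑hydroxy‑3‑methoxyphenyl)‑2‑(4‑hydroxy‑3,5‑dimethoxyphenyl)propane‑1,3‑diol | COc1cc([C@@H](O)[C@H](CO)c2cc(OC)c(O)c(OC)c2)ccc1O | target

**Summary**

Total step count: 9. Longest linear sequence: 6 steps (steps 4, 5, 6, 7, 8, 9, from syringaldehyde 9).

Steps most likely to fail:

1. Step 7. The alkenyl group may transmetalate directly to palladium (Suzuki‑type coupling), β‑alkoxide or β‑hydride elimination toward C3 may outrun reductive elimination, or the ligand may discriminate the faces of the Z‑alkene poorly. The fallback sets out from alkyne 3 (using bromide 8 and triflate 13) and comes back at alcohol 17.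
   - Alkyne 3 is diborated with B2pin2 under Pt(PPh3)4 catalysis (toluene, 80 °C, syn addition) to the cis‑1,2‑diboryl alkene F1.
   - The terminal, less hindered C–B bond is coupled with bromide 8 (PdCl2(dppf), K3PO4, dioxane/H2O) to give alkenyl pinacol boronate F2.
   - The internal C–B bond is then coupled with triflate 13 under the same type of Suzuki–Miyaura conditions to give trisubstituted alkene F3, in which rings A and B are cis.
   - Asymmetric hydroboration with monoisopinocampheylborane (THF, −25 °C), boron going to the less substituted C1 and hydrogen to C2 from the same face, then NaOH/H2O2, should give 17.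
   - Syn addition to this alkene geometry gives the same relative configuration as anti diarylation of the Z‑alkenylboronate, and the antipode of the pinene‑derived borane is chosen for the (1S,2S) series.

2. Step 2. Syn‑hydroboration may compete and erode the Z geometry, or the diol exchange on boron may stay incomplete. The fallback sets out from alkyne 3 and comes back at boronic ester 6.
   - Alkyne 3 is deprotonated (n‑BuLi, THF, −78 °C) and borylated with 2‑isopropoxy‑4,4,5,5‑tetramethyl‑1,3,2‑dioxaborolane, then HCl in Et2O, to give alkynyl pinacol boronate F4.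
   - Syn‑hydrozirconation with Cp2Zr(H)Cl (THF, rt) places zirconium on the boron‑bearing carbon, and protonolysis with water with retention gives the geometrically pure (Z)‑alkenyl pinacol boronate F5.
   - The pinacol ester is cleaved oxidatively (NaIO4, NH4OAc, acetone/H2O) to (Z)‑alkenylboronic acid F6.
   - F6 is condensed with diol 2 (MgSO4, CH2Cl2, rt) to give 6.

3. Step 9. The benzylic C1–O bond, activated by the para‑oxygenated ring A, may be hydrogenolysed during the longer exposure needed for the aliphatic benzyl ether. The fallback reverses the last two operations; it sets out from boronic ester 16 and comes back at target 18.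
   - The three benzyl ethers are hydrogenolysed while C1 still carries boron (H2, Pd/C, EtOAc/EtOH), where no benzylic C–O bond is present on the chain, giving triol boronate F7. The tertiary C–O bonds of the rigid mac ester are expected to resist.
   - The C–B bond is then oxidised with retention under mild, nearly neutral conditions (NaBO3·4H2O, THF/H2O, rt) to give 18.

Further compounds
F1 | step 7 | 2,2'‑[(E)‑3‑benzyloxyprop‑1‑ene‑1,2‑diyl]bis(4,4,5,5‑tetramethyl‑1,3,2‑dioxaborolane), boron atoms cis | CC1(C)OB(OC1(C)C)/C=C(\B1OC(C)(C)C(C)(C)O1)COCc1ccccc1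
F2 | step 7 | (E)‑2‑[3‑benzyloxy‑1‑(4‑benzyloxy‑3‑methoxyphenyl)prop‑1‑en‑2‑yl]‑4,4,5,5‑tetramethyl‑1,3,2‑dioxaborolane, ring A cis to boron | COc1cc(/C=C(\B2OC(C)(C)C(C)(C)O2)COCc2ccccc2)ccc1OCc1ccccc1
F3 | step 7 | (E)‑1‑benzyloxy‑4‑[3‑benzyloxy‑2‑(4‑benzyloxy‑3,5‑dimethoxyphenyl)prop‑1‑enyl]‑2‑methoxybenzene, rings A and B cis | COc1cc(/C=C(\c2cc(OC)c(OCc3ccccc3)c(OC)c2)COCc2ccccc2)ccc1OCc1ccccc1
F4 | step 2 | 2‑(3‑benzyloxyprop‑1‑ynyl)‑4,4,5,5‑tetramethyl‑1,3,2‑dioxaborolane | CC1(C)OB(C#CCOCc2ccccc2)OC1(C)C
F5 | step 2 | (Z)‑2‑(3‑benzyloxyprop‑1‑enyl)‑4,4,5,5‑tetramethyl‑1,3,2‑dioxaborolane | CC1(C)OB(/C=C\COCc2ccccc2)OC1(C)C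
F6 | step 2 | (Z)‑(3‑benzyloxyprop‑1‑enyl)boronic acid | OB(O)/C=C\COCc1ccccc1
F7 | step 9 | (1S,2S)‑3‑hydroxy‑1‑(4‑hydroxy‑3‑methoxyphenyl)‑2‑(4‑hydroxy‑3,5‑dimethoxyphenyl)propylboronic ester of mac diol | COc1cc([C@@H](B2O[C@@]3(C)c4cccc5cccc(c45)[C@@]3(C)O2)[C@H](CO)c2cc(OC)c(O)c(OC)c2)ccc1O
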